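**Retrosynthetic overview**

1. Numbering: ring C1 (quaternary, Me/vinyl), C2 (CH2), C3 (O-acyl), C4 (bears C11(=C13H2)–C12O2H), C5 (OH), C6 (bears C(=CH2)–C15H2OH). Target 30 ⇐ 29 ⇐ 28 ⇐ 20 by allyl-ester release, SeO2 hydroxylation at C15 and acylation of C3–OH with side-chain acid 26.
2. 20 ⇐ cis-fused α-methylene lactone 18 by lactone opening; this lactone is a temporary ring that fixes C3–O/C4 cis.
3. Key disconnection C4–C5: 18 ⇐ aldehyde–butenolide 17 by SmI2 ketyl addition/β-elimination (aldehyde carbon C5 acts as the nucleophile towards the butenolide β-carbon C4); this closes ring A and sets C4 and C5.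
4. 17 ⇐ δ-lactone 11 (acetylide addition, Noyori reduction sets C3, Pd cyclocarbonylation builds the butenolide); 11 ⇐ acid 7 by enantioselective Ireland–Claisen rearrangement (sets C1 and C6).
5. Ring order: δ-lactone 11 (opened in step 6) → butenolide (step 8) → cyclohexane ring A (step 10) → butenolide opened (step 11). Acid 26 comes from but-2-yn-1-ol.

Assumption: the (S,S)-bromoborane is taken to give the (2R,3R) acid 7 in step 3 (sense assigned by analogy with reported allyl ester cases, not checked against the original report); if the sense is opposite, the (R,R) reagent is used and nothing else changes.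

**Route**

Step 1
Reactants: 1 tert-butyl(but-3-yn-1-yloxy)dimethylsilane
Product: 3 (2E)-5-{[tert-butyl(dimethyl)silyl]oxy}-3-methylpent-2-en-1-ol, via alkenylalane 2 (not isolated)
Conditions: Me3Al, Cp2ZrCl2 (0.25 equiv), CH2Cl2, 0 °C → rt; then n-BuLi, (CH2O)n, THF, −78 °C → rt; aq. work-up
Reagents that add atoms: trimethylaluminium C[Al](C)C; paraformaldehyde (as formaldehyde) C=O
Why: Negishi zirconium-catalysed syn-carboalumination puts CH3 and Al cis across the alkyne, and the alanate is hydroxymethylated with retention, which fixes the (E)-trisubstituted alkene.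

Step 2
Reactants: 3 (2E)-5-{[tert-butyl(dimethyl)silyl]oxy}-3-methylpent-2-en-1-ol; 4 3-methylbut-3-enoic acid
Product: 5 (2E)-5-{[tert-butyl(dimethyl)silyl]oxy}-3-methylpent-2-en-1-yl 3-methylbut-3-enoate
Conditions: DCC, DMAP (5 mol %), CH2Cl2, 0 °C
Reagents that add atoms: none
Why: Steglich esterification of a primary allylic alcohol at low temperature keeps the β,γ-double bond of the acid out of conjugation.

Step 3
Reactants: 5 (2E)-5-{[tert-butyl(dimethyl)silyl]oxy}-3-methylpent-2-en-1-yl 3-methylbut-3-enoate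
Product: 7 (2R,3R)-5-{[tert-butyl(dimethyl)silyl]oxy}-3-ethenyl-3-methyl-2-(prop-1-en-2-yl)pentanoic acid, via boron ketene acetal 6 (not isolated)
Conditions: (4S,5S)-2-bromo-1,3-bis{[3,5-bis(trifluoromethyl)phenyl]sulfonyl}-4,5-diphenyl-1,3,2-diazaborolidine (1.2 equiv), Et3N, toluene/hexane, −78 → 4 °C; aq. NH4Cl
Reagents that add atoms: none
Why: Corey's enantioselective Ireland–Claisen rearrangement: the E(O) boron enolate (isopropenyl trans to O–B) and the (E)-alkene pass through a chair transition state to the (2R*,3R*) diad (C6 substituent cis to the C1 methyl in the later ring), and the chiral sulfonamide controller selects the (2R,3R) enantiomer.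

Step 4
Reactants: 7 (2R,3R)-5-{[tert-butyl(dimethyl)silyl]oxy}-3-ethenyl-3-methyl-2-(prop-1-en-2-yl)pentanoic acid
Product: 9 (2R,3R)-3-ethenyl-3-methyl-2-(prop-1-en-2-yl)pentane-1,5-diol, via silyl ether alcohol 8 (not isolated)
Conditions: LiAlH4, THF, 0 °C → rt; then 2 M HCl, MeOH, rt
Reagents that add atoms: none
Why: LiAlH4 reduces the acid to the primary alcohol without touching the alkenes or stereocentres, and dilute acid cleaves the primary silyl ether.

Step 5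
Reactants: 9 (2R,3R)-3-ethenyl-3-methyl-2-(prop-1-en-2-yl)pentane-1,5-diol
Product: 11 (4R,5R)-4-ethenyl-4-methyl-5-(prop-1-en-2-yl)oxan-2-one, via lactol 10 (not isolated)
Conditions: TEMPO (0.2 equiv), PhI(OAc)2 (2.5 equiv), CH2Cl2, rt
Reagents that add atoms: none
Why: TEMPO/PhI(OAc)2 oxidative lactonisation of a 1,5-diol: the less hindered C3 carbinol is oxidised first, the aldehyde is trapped as lactol 10 by the C5 hydroxyl and oxidised on to the δ-lactone, which also masks the C5 oxygen.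

Step 6
Reactants: 11 (4R,5R)-4-ethenyl-4-methyl-5-(prop-1-en-2-yl)oxan-2-one; 12 tert-butyldimethyl(prop-2-yn-1-yloxy)silane
Product: 14 (6R,7R)-1-{[tert-butyl(dimethyl)silyl]oxy}-6-ethenyl-8-hydroxy-6-methyl-7-(prop-1-en-2-yl)oct-2-yn-4-one, via lithium acetylide 13 (not isolated)
Conditions: 12, n-BuLi, THF, −78 °C; then 11, −78 °C; sat. NH4Cl
Reagents that add atoms: none
Why: mono-addition of a lithium acetylide to a lactone at −78 °C (the tetrahedral intermediate survives until the quench) gives the ynone, which is in equilibrium with its cyclic hemiketal.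

Step 7
Reactants: 14 (6R,7R)-1-{[tert-butyl(dimethyl)silyl]oxy}-6-ethenyl-8-hydroxy-6-methyl-7-(prop-1-en-2-yl)oct-2-yn-4-one
Product: 15 (4R,6R,7R)-1-{[tert-butyl(dimethyl)silyl]oxy}-6-ethenyl-6-methyl-7-(prop-1-en-2-yl)oct-2-yne-4,8-diol
Conditions: Ru[(R,R)-TsNCH(Ph)CH(Ph)NH](p-cymene) (2 mol %), i-PrOH, rt
Reagents that add atoms: none
Why: Noyori asymmetric transfer hydrogenation of an alkynyl ketone, in which the alkynyl group acts as the π-substituent so that the (R,R)-catalyst gives the (R)-carbinol at C3 under reagent control (the open ynone is drained from the hemiketal equilibrium).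

Step 8
Reactants: 15 (4R,6R,7R)-1-{[tert-butyl(dimethyl)silyl]oxy}-6-ethenyl-6-methyl-7-(prop-1-en-2-yl)oct-2-yne-4,8-diol
Product: 16 (5R)-3-({[tert-butyl(dimethyl)silyl]oxy}methyl)-5-[(2R,3R)-2-ethenyl-3-(hydroxymethyl)-2,4-dimethylpent-4-en-1-yl]furan-2(5H)-one
Conditions: Pd2(dba)3·CHCl3 (2 mol %), dppb (4 mol %), CO/H2 (1:1, 40 atm), CH2Cl2, 95 °C
Reagents that add atoms: carbon monoxide [C-]#[O+]
Why: palladium-catalysed cyclocarbonylation of a propargylic alcohol (Alper type): hydropalladation, CO insertion at the distal alkyne carbon and acyl capture by the C3 hydroxyl give the 3-substituted butenolide with C3 untouched.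

Step 9
Reactants: 16 (5R)-3-({[tert-butyl(dimethyl)silyl]oxy}methyl)-5-[(2R,3R)-2-ethenyl-3-(hydroxymethyl)-2,4-dimethylpent-4-en-1-yl]furan-2(5H)-one
Product: 17 (2R,3R)-4-[(2R)-4-({[tert-butyl(dimethyl)silyl]oxy}methyl)-5-oxo-2,5-dihydrofuran-2-yl]-3-ethenyl-3-methyl-2-(prop-1-en-2-yl)butanal
Conditions: Dess–Martin periodinane, pyridine, CH2Cl2, 0 °C; used at once
Reagents that add atoms: none
Why: Dess–Martin oxidation under buffered, cold conditions gives the β,γ-unsaturated aldehyde without epimerising C6 or moving the double bond.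

Step 10
Reactants: 17 (2R,3R)-4-[(2R)-4-({[tert-butyl(dimethyl)silyl]oxy}methyl)-5-oxo-2,5-dihydrofuran-2-yl]-3-ethenyl-3-methyl-2-(prop-1-en-2-yl)butanal
Product: 18 (3aS,4R,5R,6R,7aR)-6-ethenyl-4-hydroxy-6-methyl-3-methylidene-5-(prop-1-en-2-yl)hexahydro-1-benzofuran-2(3H)-one
Conditions: SmI2 (2.5 equiv), HMPA (10 equiv), THF, −78 → −20 °C, slow addition of 17 (5 mM); sat. NH4Cl
Reagents that add atoms: none
Why: Proposed new method: SmI2/HMPA reduces the aldehyde to a ketyl, whose nucleophilic carbon C5 adds 6-exo to the electrophilic β-carbon C4 of the butenolide; the tether from C3 forces the cis ring fusion (C3–O/C4–C11 cis), the bulky HMPA-solvated O–Sm group turns away from the lactone (C5–O trans to C4–C11, cis to the C6 substituent), and the samarium enolate then expels silyloxide to give the α-methylene lactone; the closest known reaction types are SmI2 ketyl–olefin cyclisations onto enoates and β-elimination of β-oxygenated samarium enolates.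

Step 11
Reactants: 18 (3aS,4R,5R,6R,7aR)-6-ethenyl-4-hydroxy-6-methyl-3-methylidene-5-(prop-1-en-2-yl)hexahydro-1-benzofuran-2(3H)-one
Product: 20 prop-2-en-1-yl 2-[(1R,2R,3R,4R,6R)-4-ethenyl-2,6-dihydroxy-4-methyl-3-(prop-1-en-2-yl)cyclohexyl]prop-2-enoate, via lithium carboxylate 19 (not isolated)
Conditions: LiOH·H2O (1.1 equiv), THF/H2O, 0 °C; concentrate; then allyl bromide, DMF, rt
Reagents that add atoms: lithium hydroxide [Li+].[OH-]; allyl bromide C=CCBr
Why: saponification of the lactone and SN2 O-alkylation of the carboxylate free the C3 hydroxyl while keeping the acid from closing back to the lactone.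

Step 12
Reactants: 21 but-2-yn-1-ol
Product: 23 (2Z)-3-iodobut-2-en-1-ol, via cyclic alkenylalanate 22 (not isolated)
Conditions: NaAlH2(OCH2CH2OCH3)2, THF, 0 °C → rt; EtOAc; then I2, −78 → 0 °C
Reagents that add atoms: iodine II
Why: hydroxyl-directed trans-hydroalumination places aluminium on C3 cis to the CH2O group, and iodinolysis with retention gives the (Z)-iodide.

Step 13
Reactants: 23 (2Z)-3-iodobut-2-en-1-ol
Product: 26 (2Z)-4-(acetyloxy)-2-methylbut-2-enoic acid, via dilithio alkoxide 24 (not isolated), via dilithium carboxylate 25 (not isolated)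
Conditions: t-BuLi (3.1 equiv), Et2O, −78 °C; CO2, then N2 purge; Ac2O (1.05 equiv), −78 → 0 °C; cold 1 M HCl
Reagents that add atoms: carbon dioxide O=C=O; acetic anhydride CC(=O)OC(C)=O
Why: iodine–lithium exchange with retention of geometry, carboxylation of the alkenyllithium and O-acetylation of the alkoxide (far more nucleophilic than the carboxylate) give the (Z)-acid, which cannot lactonise once acetylated.

Step 14
Reactants: 20 prop-2-en-1-yl 2-[(1R,2R,3R,4R,6R)-4-ethenyl-2,6-dihydroxy-4-methyl-3-(prop-1-en-2-yl)cyclohexyl]prop-2-enoate; 26 (2Z)-4-(acetyloxy)-2-methylbut-2-enoic acid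
Product: 28 prop-2-en-1-yl 2-[(1S,2R,3R,4R,6R)-6-{[(2Z)-4-(acetyloxy)-2-methylbut-2-enoyl]oxy}-4-ethenyl-2-hydroxy-4-methyl-3-(prop-1-en-2-yl)cyclohexyl]prop-2-enoate, via mixed anhydride 27 (not isolated)
Conditions: 26, 2,4,6-trichlorobenzoyl chloride, Et3N, toluene, rt; filter; then 20, toluene, 80 °C
Reagents that add atoms: none
Why: Yamaguchi esterification through the preformed mixed anhydride without a nucleophilic catalyst (the protocol used for angelates) keeps the (Z)-geometry, and the C3 hydroxyl reacts in preference to the C5 hydroxyl, which is flanked by two branched carbons.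

Step 15
Reactants: 28 prop-2-en-1-yl 2-[(1S,2R,3R,4R,6R)-6-{[(2Z)-4-(acetyloxy)-2-methylbut-2-enoyl]oxy}-4-ethenyl-2-hydroxy-4-methyl-3-(prop-1-en-2-yl)cyclohexyl]prop-2-enoate
Product: 29 prop-2-en-1-yl 2-[(1S,2R,3S,4R,6R)-6-{[(2Z)-4-(acetyloxy)-2-methylbut-2-enoyl]oxy}-4-ethenyl-2-hydroxy-3-(3-hydroxyprop-1-en-2-yl)-4-methylcyclohexyl]prop-2-enoate
Conditions: SeO2 (0.3 equiv), t-BuOOH (3 equiv), CH2Cl2, 0 °C → rt
Reagents that add atoms: selenium dioxide O=[Se]=O (catalytic oxygen carrier); tert-butyl hydroperoxide CC(C)(C)OO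
Why: SeO2-catalysed allylic hydroxylation (ene reaction then [2,3]-shift) occurs at the methyl group of the isopropenyl unit, the only electron-rich alkene that carries allylic hydrogens.

Step 16
Reactants: 29 prop-2-en-1-yl 2-[(1S,2R,3S,4R,6R)-6-{[(2Z)-4-(acetyloxy)-2-methylbut-2-enoyl]oxy}-4-ethenyl-2-hydroxy-3-(3-hydroxyprop-1-en-2-yl)-4-methylcyclohexyl]prop-2-enoate
Product: 30 2-[(1S,2R,3S,4R,6R)-6-{[(2Z)-4-(acetyloxy)-2-methylbut-2-enoyl]oxy}-4-ethenyl-2-hydroxy-3-(3-hydroxyprop-1-en-2-yl)-4-methylcyclohexyl]prop-2-enoic acid (target)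
Conditions: Pd(PPh3)4 (5 mol %), N-methylaniline (3 equiv), THF, 0 °C
Reagents that add atoms: none
Why: Tsuji–Trost deallylation: zerovalent palladium ionises the unsubstituted allyl ester much faster than the trisubstituted, electron-poor allylic acetate of the side chain, and the weakly nucleophilic N-methylaniline takes the allyl group without adding to the acrylate.

**Compound list**

1 | tert-butyl(but-3-yn-1-yloxy)dimethylsilane | C#CCCO[Si](C)(C)C(C)(C)C | starting material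
2 | [(1E)-4-{[tert-butyl(dimethyl)silyl]oxy}-2-methylbut-1-en-1-yl]dimethylalumane | C[Al](C)/C=C(\C)CCO[Si](C)(C)C(C)(C)C | intermediate
3 | (2E)-5-{[tert-butyl(dimethyl)silyl]oxy}-3-methylpent-2-en-1-ol | OC/C=C(\C)CCO[Si](C)(C)C(C)(C)C | intermediate
4 | 3-methylbut-3-enoic acid | C=C(C)CC(=O)O | starting material
5 | (2E)-5-{[tert-butyl(dimethyl)silyl]oxy}-3-methylpent-2-en-1-yl 3-methylbut-3-enoate | C=C(C)CC(=O)OC/C=C(\C)CCO[Si](C)(C)C(C)(C)C | intermediate
6 | E(O) boron ketene acetal of 5 with the (4S,5S)-diazaborolidine | C=C(C)/C=C(\OC/C=C(\C)CCO[Si](C)(C)C(C)(C)C)OB1N(S(=O)(=O)c2cc(C(F)(F)F)cc(C(F)(F)F)c2)[C@@H](c2ccccc2)[C@H](c2ccccc2)N1S(=O)(=O)c1cc(C(F)(F)F)cc(C(F)(F)F)c1 | intermediate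
7 | (2R,3R)-5-{[tert-butyl(dimethyl)silyl]oxy}-3-ethenyl-3-methyl-2-(prop-1-en-2-yl)pentanoic acid | OC(=O)[C@H](C(C)=C)[C@@](C)(C=C)CCO[Si](C)(C)C(C)(C)C | intermediate
8 | (2R,3R)-5-{[tert-butyl(dimethyl)silyl]oxy}-3-ethenyl-3-methyl-2-(prop-1-en-2-yl)pentan-1-ol | OC[C@H](C(C)=C)[C@@](C)(C=C)CCO[Si](C)(C)C(C)(C)C | intermediate
9 | (2R,3R)-3-ethenyl-3-methyl-2-(prop-1-en-2-yl)pentane-1,5-diol | OC[C@H](C(C)=C)[C@@](C)(C=C)CCO | intermediate
10 | (4R,5R)-4-ethenyl-4-methyl-5-(prop-1-en-2-yl)oxan-2-ol (anomer mixture) | OC1C[C@](C)(C=C)[C@@H](C(C)=C)CO1 | intermediate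
11 | (4R,5R)-4-ethenyl-4-methyl-5-(prop-1-en-2-yl)oxan-2-one | O=C1C[C@](C)(C=C)[C@@H](C(C)=C)CO1 | intermediate
12 | tert-butyldimethyl(prop-2-yn-1-yloxy)silane | C#CCO[Si](C)(C)C(C)(C)C | starting material
13 | lithium 3-{[tert-butyl(dimethyl)silyl]oxy}prop-1-yn-1-ide | [Li]C#CCO[Si](C)(C)C(C)(C)C | intermediate
14 | (6R,7R)-1-{[tert-butyl(dimethyl)silyl]oxy}-6-ethenyl-8-hydroxy-6-methyl-7-(prop-1-en-2-yl)oct-2-yn-4-one | OC[C@H](C(C)=C)[C@@](C)(C=C)CC(=O)C#CCO[Si](C)(C)C(C)(C)C | intermediate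
15 | (4R,6R,7R)-1-{[tert-butyl(dimethyl)silyl]oxy}-6-ethenyl-6-methyl-7-(prop-1-en-2-yl)oct-2-yne-4,8-diol | OC[C@H](C(C)=C)[C@@](C)(C=C)C[C@@H](O)C#CCO[Si](C)(C)C(C)(C)C | intermediate
16 | (5R)-3-({[tert-butyl(dimethyl)silyl]oxy}methyl)-5-[(2R,3R)-2-ethenyl-3-(hydroxymethyl)-2,4-dimethylpent-4-en-1-yl]furan-2(5H)-one | OC[C@H](C(C)=C)[C@@](C)(C=C)C[C@H]1OC(=O)C(CO[Si](C)(C)C(C)(C)C)=C1 | intermediate
17 | (2R,3R)-4-[(2R)-4-({[tert-butyl(dimethyl)silyl]oxy}methyl)-5-oxo-2,5-dihydrofuran-2-yl]-3-ethenyl-3-methyl-2-(prop-1-en-2-yl)butanal | O=C[C@H](C(C)=C)[C@@](C)(C=C)C[C@H]1OC(=O)C(CO[Si](C)(C)C(C)(C)C)=C1 | intermediate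
18 | (3aS,4R,5R,6R,7aR)-6-ethenyl-4-hydroxy-6-methyl-3-methylidene-5-(prop-1-en-2-yl)hexahydro-1-benzofuran-2(3H)-one | C=C[C@@]1(C)C[C@H]2OC(=O)C(=C)[C@H]2[C@H](O)[C@@H]1C(C)=C | intermediate
19 | lithium 2-[(1R,2R,3R,4R,6R)-4-ethenyl-2,6-dihydroxy-4-methyl-3-(prop-1-en-2-yl)cyclohexyl]prop-2-enoate | C=C[C@@]1(C)C[C@@H](O)[C@@H](C(=C)C(=O)[O-])[C@H](O)[C@@H]1C(C)=C.[Li+] | intermediate
20 | prop-2-en-1-yl 2-[(1R,2R,3R,4R,6R)-4-ethenyl-2,6-dihydroxy-4-methyl-3-(prop-1-en-2-yl)cyclohexyl]prop-2-enoate | C=C[C@@]1(C)C[C@@H](O)[C@@H](C(=C)C(=O)OCC=C)[C@H](O)[C@@H]1C(C)=C | intermediate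
21 | but-2-yn-1-ol | CC#CCO | starting material
22 | sodium 2,2-bis(2-methoxyethoxy)-3-methyl-2,5-dihydro-1,2-oxaluminol-2-uide (cyclic alkenylalanate) | CC1=CCO[Al-]1(OCCOC)OCCOC.[Na+] | intermediate
23 | (2Z)-3-iodobut-2-en-1-ol | C/C(I)=C/CO | intermediate
24 | lithium (2E)-3-lithiobut-2-en-1-olate | C/C([Li])=C/CO[Li] | intermediate
25 | dilithium (2Z)-2-methyl-4-oxidobut-2-enoate | [Li]OC/C=C(/C)C(=O)O[Li] | intermediate
26 | (2Z)-4-(acetyloxy)-2-methylbut-2-enoic acid | O=C(O)/C(C)=C\COC(C)=O | intermediate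
27 | (2Z)-4-(acetyloxy)-2-methylbut-2-enoic 2,4,6-trichlorobenzoic anhydride | O=C(OC(=O)c1c(Cl)cc(Cl)cc1Cl)/C(C)=C\COC(C)=O | intermediate
28 | prop-2-en-1-yl 2-[(1S,2R,3R,4R,6R)-6-{[(2Z)-4-(acetyloxy)-2-methylbut-2-enoyl]oxy}-4-ethenyl-2-hydroxy-4-methyl-3-(prop-1-en-2-yl)cyclohexyl]prop-2-enoate | C=C[C@@]1(C)C[C@@H](OC(=O)/C(C)=C\COC(C)=O)[C@@H](C(=C)C(=O)OCC=C)[C@H](O)[C@@H]1C(C)=C | intermediate
29 | prop-2-en-1-yl 2-[(1S,2R,3S,4R,6R)-6-{[(2Z)-4-(acetyloxy)-2-methylbut-2-enoyl]oxy}-4-ethenyl-2-hydroxy-3-(3-hydroxyprop-1-en-2-yl)-4-methylcyclohexyl]prop-2-enoate | C=C[C@@]1(C)C[C@@H](OC(=O)/C(C)=C\COC(C)=O)[C@@H](C(=C)C(=O)OCC=C)[C@H](O)[C@@H]1C(=C)CO | intermediate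
30 | 2-[(1S,2R,3S,4R,6R)-6-{[(2Z)-4-(acetyloxy)-2-methylbut-2-enoyl]oxy}-4-ethenyl-2-hydroxy-3-(3-hydroxyprop-1-en-2-yl)-4-methylcyclohexyl]prop-2-enoic acid | C=C[C@@]1(C)C[C@@H](OC(=O)/C(C)=C\COC(C)=O)[C@@H](C(=C)C(=O)O)[C@H](O)[C@@H]1C(=C)CO | target

**Step count and risks**

Total step count: 16. Longest linear sequence: 14 steps (steps 1–11 and 14–16); steps 12–13 make the side-chain acid.

The three steps most likely to fail:

- **Step 10 (SmI2 ketyl cyclisation/β-elimination).** The cascade is unprecedented in this exact form. The C5 epimer is of similar strain and could compete, and the silyloxide may fail to leave, or the product may be over-reduced. Fallback: the route sets out from aldehyde 17. HF·pyridine (THF, 0 °C) frees the allylic alcohol to give (2R,3R)-3-ethenyl-4-[(2R)-4-(hydroxymethyl)-5-oxo-2,5-dihydrofuran-2-yl]-3-methyl-2-(prop-1-en-2-yl)butanal F1. PPh3/NBS (CH2Cl2, −20 °C) turns it into (2R,3R)-4-[(2R)-4-(bromomethyl)-5-oxo-2,5-dihydrofuran-2-yl]-3-ethenyl-3-methyl-2-(prop-1-en-2-yl)butanal F2. CrCl2 (THF, rt, high dilution) then closes ring A by an intramolecular Nozaki–Hiyama–Kishi-type allylation. Its closed chair transition state, with the ring-locked (E)-γ-substituted allylchromium, should give the anti product (C5–O trans to C4–C11), and the route is rejoined at lactone 18.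

- **Step 8 (one-step Pd cyclocarbonylation).** It needs 95 °C and syngas on a polyene diol, so alkene reduction or low conversion is possible. Fallback: the route sets out from diol 15. NaAlH2(OCH2CH2OCH3)2 (THF, 0 °C) then I2 (−78 °C) gives, by hydroxyl-directed trans-hydroalumination (H to C4, iodine to C11), (2Z,4R,6R,7R)-1-{[tert-butyl(dimethyl)silyl]oxy}-6-ethenyl-2-iodo-6-methyl-7-(prop-1-en-2-yl)oct-2-ene-4,8-diol F3. Carbonylative lactonisation (PdCl2(PPh3)2, CO 1 atm, Et3N, THF, 50 °C) then returns to butenolide 16.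

- **Step 15 (late SeO2 hydroxylation).** Yields are usually moderate, over-oxidation to the enal is common, and the substrate carries several other alkenes. Fallback: the route sets out from ester 28. Ene-type allylic chlorination of the isopropenyl group (Ca(OCl)2, solid CO2, CH2Cl2/H2O, 0 °C) gives prop-2-en-1-yl 2-[(1S,2R,3S,4R,6R)-6-{[(2Z)-4-(acetyloxy)-2-methylbut-2-enoyl]oxy}-3-(3-chloroprop-1-en-2-yl)-4-ethenyl-2-hydroxy-4-methylcyclohexyl]prop-2-enoate F4. HCO2Na (Bu4NI cat., DMF, rt) gives prop-2-en-1-yl 2-[(1S,2R,3S,4R,6R)-6-{[(2Z)-4-(acetyloxy)-2-methylbut-2-enoyl]oxy}-4-ethenyl-3-[3-(formyloxy)prop-1-en-2-yl]-2-hydroxy-4-methylcyclohexyl]prop-2-enoate F5. KHCO3/MeOH (0 °C) cleaves only the formate and returns to alcohol 29.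

Further compounds

F1 | step 10 | (2R,3R)-3-ethenyl-4-[(2R)-4-(hydroxymethyl)-5-oxo-2,5-dihydrofuran-2-yl]-3-methyl-2-(prop-1-en-2-yl)butanal | O=C[C@H](C(C)=C)[C@@](C)(C=C)C[C@H]1OC(=O)C(CO)=C1
F2 | step 10 | (2R,3R)-4-[(2R)-4-(bromomethyl)-5-oxo-2,5-dihydrofuran-2-yl]-3-ethenyl-3-methyl-2-(prop-1-en-2-yl)butanal | O=C[C@H](C(C)=C)[C@@](C)(C=C)C[C@H]1OC(=O)C(CBr)=C1
F3 | step 8 | (2Z,4R,6R,7R)-1-{[tert-butyl(dimethyl)silyl]oxy}-6-ethenyl-2-iodo-6-methyl-7-(prop-1-en-2-yl)oct-2-ene-4,8-diol | OC[C@H](C(C)=C)[C@@](C)(C=C)C[C@@H](O)/C=C(\I)CO[Si](C)(C)C(C)(C)C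
F4 | step 15 | prop-2-en-1-yl 2-[(1S,2R,3S,4R,6R)-6-{[(2Z)-4-(acetyloxy)-2-methylbut-2-enoyl]oxy}-3-(3-chloroprop-1-en-2-yl)-4-ethenyl-2-hydroxy-4-methylcyclohexyl]prop-2-enoate | C=C[C@@]1(C)C[C@@H](OC(=O)/C(C)=C\COC(C)=O)[C@@H](C(=C)C(=O)OCC=C)[C@H](O)[C@@H]1C(=C)CCl
F5 | step 15 | prop-2-en-1-yl 2-[(1S,2R,3S,4R,6R)-6-{[(2Z)-4-(acetyloxy)-2-methylbut-2-enoyl]oxy}-4-ethenyl-3-[3-(formyloxy)prop-1-en-2-yl]-2-hydroxy-4-methylcyclohexyl]prop-2-enoate | C=C[C@@]1(C)C[C@@H](OC(=O)/C(C)=C\COC(C)=O)[C@@H](C(=C)C(=O)OCC=C)[C@H](O)[C@@H]1C(=C)COC=O
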